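**Retrosynthetic overview**
1. The target comes from neutral global O-debenzylation of its tri-O-benzyl ether. No acid or base is allowed late, because both aryl groups sit on the concave (endo) face.
2. The tetrahydrofuran ring is formed last. The C6–C6a bond is made by Rh-carbene 1,5-C–H insertion of an α-diazo-γ-lactone into an ArCH2–O ether, which sets C6 and C6a.
3. The diazo lactone comes from a 4,5-cis γ-aryl-γ-lactone, the lactone ring of the target. That lactone is made by translactonisation and O-benzylation of a β-(hydroxybenzyl)butyrolactone.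
4. The butyrolactone comes from a D-proline anti cross-aldol of methyl 4-oxobutanoate with O-benzylsyringaldehyde followed by NaBH4, which sets C3 and C3a.
5. Ring order: temporary butyrolactone, then the target γ-lactone, then the tetrahydrofuran.

Assumption: the SMILES is read as (3S,3aS,6S,6aR) in furo[3,4-c]furan-1-one numbering (C-1 carbonyl, C-3 syringyl carbon, C-6 catechol carbon), meaning all four ring hydrogens are cis and both aryl groups are endo, and the two O-benzylated aryl building blocks, methyl 4-oxobutanoate and D-proline are bought.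

**Step 1**
Reactants: 1 4-(benzyloxy)-3,5-dimethoxybenzaldehyde; 2 methyl 4-oxobutanoate
Product: 5 (4S)-4-{(S)-[4-(benzyloxy)-3,5-dimethoxyphenyl](hydroxy)methyl}dihydrofuran-2(3H)-one, via aldol aldehyde 3 (not isolated), via diol ester 4 (not isolated)
Conditions: D-proline (20 mol %), DMF, 4 °C, 2 added by syringe pump; then MeOH, NaBH4, −20 → 0 °C; aq NH4Cl; minor syn isomer removed by chromatography or recrystallisation
Reagents that add atoms: none
Why: This is a proline-enamine (List–Houk) direct cross-aldol followed by borohydride reduction and spontaneous lactonisation, in which the E-enamine of 2 formed with D-proline attacks the Si face of non-enolisable 1 through the acid-organised chair-like transition state, giving the anti adduct with the carbinol carbon S and the adjacent carbon R in 3 (S in 4 and 5 by priority change only), while reduction and ring closure touch neither centre.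

**Step 2**
Reactants: 5 (4S)-4-{(S)-[4-(benzyloxy)-3,5-dimethoxyphenyl](hydroxy)methyl}dihydrofuran-2(3H)-one; 6 3,4-bis(benzyloxy)benzyl chloride
Product: 8 (4S,5S)-5-[4-(benzyloxy)-3,5-dimethoxyphenyl]-4-({[3,4-bis(benzyloxy)phenyl]methoxy}methyl)dihydrofuran-2(3H)-one, via cis-hydroxymethyl lactone 7 (not isolated)
Conditions: NaH (1.1 equiv), THF–DMF (4:1), 0 °C, 30 min; then 6, 0 °C → rt
Reagents that add atoms: none
Why: This is a translactonisation coupled to a Williamson ether synthesis under Curtin–Hammett control, in which the benzylic alkoxide of 5 attacks the lactone carbonyl and releases the unhindered primary alkoxide of 7, which 6 benzylates far faster than the flanked secondary alkoxide, and since only acyl–oxygen bonds change both stereocentres are retained and the anti aldol relationship becomes the 4,5-cis lactone.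

**Step 3**
Reactants: 8 (4S,5S)-5-[4-(benzyloxy)-3,5-dimethoxyphenyl]-4-({[3,4-bis(benzyloxy)phenyl]methoxy}methyl)dihydrofuran-2(3H)-one
Product: 10 (4S,5S)-5-[4-(benzyloxy)-3,5-dimethoxyphenyl]-4-({[3,4-bis(benzyloxy)phenyl]methoxy}methyl)-3-diazodihydrofuran-2(3H)-one, via trifluoroacetyl lactone 9 (not isolated)
Conditions: LiHMDS, THF, −78 °C; CF3CO2CH2CF3, −78 °C; cold 1 M HCl quench; crude 9: MsN3, Et3N, H2O (1 equiv), MeCN, rt
Reagents that add atoms: methanesulfonyl azide, CS(=O)(=O)N=[N+]=[N-]; 2,2,2-trifluoroethyl trifluoroacetate, O=C(OCC(F)(F)F)C(F)(F)F (its CF3CO group stays only in intermediate 9)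
Why: This is a Danheiser detrifluoroacetylative (Regitz-type) diazo transfer, in which Claisen trifluoroacetylation of the lithium enolate makes C-3 acidic enough for triethylamine so that mesyl azide delivers N2 with loss of the trifluoroacetyl group, and C-4 and C-5 are untouched because C-3 is the only enolisable position and has no β-leaving group.

**Step 4**
Reactants: 10 (4S,5S)-5-[4-(benzyloxy)-3,5-dimethoxyphenyl]-4-({[3,4-bis(benzyloxy)phenyl]methoxy}methyl)-3-diazodihydrofuran-2(3H)-one
Product: 11 (3S,3aS,6S,6aR)-6-[3,4-bis(benzyloxy)phenyl]-3-[4-(benzyloxy)-3,5-dimethoxyphenyl]tetrahydro-1H,3H-furo[3,4-c]furan-1-one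
Conditions: Rh2(OAc)4 (2 mol %), CH2Cl2, reflux, slow addition of 10
Reagents that add atoms: none
Why: This is a rhodium(II)-carbene intramolecular 1,5-C–H insertion into the oxygen-activated benzylic ether C–H bond, in which the tether on C-4 can reach the carbene only from its own face so the new tetrahydrofuran is cis-fused (C-6a R), and the concerted chair-like Taber-type transition state with the aryl group pseudo-equatorial leaves that aryl group on the concave face over the flat carbonyl carbon (C-6 S, kinetic endo product), remote from the endo aryl group at the diagonal C-3.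

**Step 5**
Reactants: 11 (3S,3aS,6S,6aR)-6-[3,4-bis(benzyloxy)phenyl]-3-[4-(benzyloxy)-3,5-dimethoxyphenyl]tetrahydro-1H,3H-furo[3,4-c]furan-1-one
Product: 12 (3S,3aS,6S,6aR)-6-(3,4-dihydroxyphenyl)-3-(4-hydroxy-3,5-dimethoxyphenyl)tetrahydro-1H,3H-furo[3,4-c]furan-1-one
Conditions: H2 (1 atm), 10 % Pd/C, EtOAc, rt, stopped at 3 equiv H2 uptake; filtration under argon, neutral silica
Reagents that add atoms: none
Why: This is a heterogeneous catalytic hydrogenolysis in which the three primary aryl benzyl ethers are cleaved much faster than the two hindered secondary ring C–O bonds, and the neutral aprotic medium offers neither acid nor base to open a quinone methide, so all four stereocentres of the strained endo,endo skeleton persist.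

**Compound list**
1 | 4-(benzyloxy)-3,5-dimethoxybenzaldehyde | COc1cc(C=O)cc(OC)c1OCc1ccccc1 | starting material
2 | methyl 4-oxobutanoate | COC(=O)CCC=O | starting material
3 | methyl (3R,4S)-4-[4-(benzyloxy)-3,5-dimethoxyphenyl]-3-formyl-4-hydroxybutanoate (aldol aldehyde) | COc1cc([C@@H](O)[C@H](C=O)CC(=O)OC)cc(OC)c1OCc1ccccc1 | intermediate
4 | methyl (3S,4S)-4-[4-(benzyloxy)-3,5-dimethoxyphenyl]-4-hydroxy-3-(hydroxymethyl)butanoate (diol ester) | COc1cc([C@@H](O)[C@H](CO)CC(=O)OC)cc(OC)c1OCc1ccccc1 | intermediate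
5 | (4S)-4-{(S)-[4-(benzyloxy)-3,5-dimethoxyphenyl](hydroxy)methyl}dihydrofuran-2(3H)-one | COc1cc([C@@H](O)[C@H]2CC(=O)OC2)cc(OC)c1OCc1ccccc1 | intermediate
6 | 3,4-bis(benzyloxy)benzyl chloride | ClCc1ccc(OCc2ccccc2)c(OCc2ccccc2)c1 | starting material
7 | (4S,5S)-5-[4-(benzyloxy)-3,5-dimethoxyphenyl]-4-(hydroxymethyl)dihydrofuran-2(3H)-one (cis-hydroxymethyl lactone, present in step 2 as its sodium alkoxide) | COc1cc([C@H]2OC(=O)C[C@H]2CO)cc(OC)c1OCc1ccccc1 | intermediate
8 | (4S,5S)-5-[4-(benzyloxy)-3,5-dimethoxyphenyl]-4-({[3,4-bis(benzyloxy)phenyl]methoxy}methyl)dihydrofuran-2(3H)-one | COc1cc([C@H]2OC(=O)C[C@H]2COCc2ccc(OCc3ccccc3)c(OCc3ccccc3)c2)cc(OC)c1OCc1ccccc1 | intermediate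
9 | (4S,5S)-5-[4-(benzyloxy)-3,5-dimethoxyphenyl]-4-({[3,4-bis(benzyloxy)phenyl]methoxy}methyl)-3-(trifluoroacetyl)dihydrofuran-2(3H)-one (C-3 epimers/enol) | COc1cc([C@H]2OC(=O)C(C(=O)C(F)(F)F)[C@H]2COCc2ccc(OCc3ccccc3)c(OCc3ccccc3)c2)cc(OC)c1OCc1ccccc1 | intermediate
10 | (4S,5S)-5-[4-(benzyloxy)-3,5-dimethoxyphenyl]-4-({[3,4-bis(benzyloxy)phenyl]methoxy}methyl)-3-diazodihydrofuran-2(3H)-one | COc1cc([C@H]2OC(=O)C(=[N+]=[N-])[C@H]2COCc2ccc(OCc3ccccc3)c(OCc3ccccc3)c2)cc(OC)c1OCc1ccccc1 | intermediate
11 | (3S,3aS,6S,6aR)-6-[3,4-bis(benzyloxy)phenyl]-3-[4-(benzyloxy)-3,5-dimethoxyphenyl]tetrahydro-1H,3H-furo[3,4-c]furan-1-one | COc1cc([C@H]2OC(=O)[C@@H]3[C@H]2CO[C@@H]3c2ccc(OCc4ccccc4)c(OCc4ccccc4)c2)cc(OC)c1OCc1ccccc1 | intermediate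
12 | (3S,3aS,6S,6aR)-6-(3,4-dihydroxyphenyl)-3-(4-hydroxy-3,5-dimethoxyphenyl)tetrahydro-1H,3H-furo[3,4-c]furan-1-one (CNP0224550.1) | COc1cc([C@H]2OC(=O)[C@@H]3[C@H]2CO[C@@H]3c2ccc(O)c(O)c2)cc(OC)c1O | target

Total step count: 5. Longest linear sequence: 5.

**Steps most likely to fail**

**Step 2.** The alkoxide equilibrium may lie on the side of 5, or the secondary alkoxide may be benzylated competitively. Either would give the regioisomeric ether. The fallback fixes the lactone regiochemistry through oxidation level instead of an equilibrium. It sets out from 3, this time isolated after the aldol, and comes back at 8.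
- Pinnick oxidation (NaClO2, NaH2PO4, 2-methyl-2-butene, t-BuOH–H2O) gives the hydroxy acid monoester F1. In F1 only the benzylic hydroxyl can form a γ-lactone.
- With catalytic PPTS it closes to the cis-lactone acid F2.
- BH3·SMe2 (THF, 0 °C) reduces the free acid chemoselectively to alcohol 7, which is isolated.
- Alcohol 7 is etherified with 6 under non-equilibrating conditions (Ag2O, CH2Cl2, dark) to give 8.

**Step 4.** A 1,2-hydride shift to the butenolide may compete, or the endo selectivity may erode on the cis-lactone. The fallback replaces the carbene insertion by an acyl transfer and oxocarbenium reduction. It sets out from 7, isolated as in the fallback above, and comes back at 11.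
- Esterification with 3,4-bis(benzyloxy)benzoic acid (EDC, DMAP) gives the benzoate ester F3.
- LiHMDS (2.2 equiv, THF, −78 °C) triggers an intramolecular Claisen condensation (Baker–Venkataraman-type O-to-C acyl shift).
- The liberated primary alcohol closes onto the aryl ketone to give the cis-fused bicyclic hemiketal F4.
- Et3SiH/BF3·OEt2 (CH2Cl2, −78 °C) reduces the aryl oxocarbenium ion by hydride delivery to the convex face. This pushes the aryl group endo and gives 11.

**Step 5.** The benzylic lactone C–O bond may be hydrogenolysed, or the free p-hydroxybenzylic ester may epimerise. The fallback removes the labile benzylic ester before hydrogen is used. It sets out from 11 and comes back at 12.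
- LiOH (1.05 equiv, THF–H2O, 0 °C) opens the lactone to the lithium hydroxy carboxylate F5.
- The benzylic alcohol of F5 is inert to Pd/C in neutral to weakly basic medium.
- Hydrogenolysis (H2, Pd/C, THF–H2O) followed by one equivalent of acetic acid gives the tetrahydroxy acid F6.
- Carboxyl activation (EDC·HCl, THF, 0 °C) re-closes the lactone by acyl–oxygen bond formation, with retention at C-3, to give 12.

**Further compounds**
F1 | step 2 | (2R)-2-{(S)-[4-(benzyloxy)-3,5-dimethoxyphenyl](hydroxy)methyl}-4-methoxy-4-oxobutanoic acid (hydroxy acid monoester) | COc1cc([C@@H](O)[C@H](C(=O)O)CC(=O)OC)cc(OC)c1OCc1ccccc1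
F2 | step 2 | (2S,3R)-2-[4-(benzyloxy)-3,5-dimethoxyphenyl]-5-oxotetrahydrofuran-3-carboxylic acid (cis-lactone acid) | COc1cc([C@H]2OC(=O)C[C@H]2C(=O)O)cc(OC)c1OCc1ccccc1
F3 | step 4 | {(2S,3S)-2-[4-(benzyloxy)-3,5-dimethoxyphenyl]-5-oxotetrahydrofuran-3-yl}methyl 3,4-bis(benzyloxy)benzoate (benzoate ester) | COc1cc([C@H]2OC(=O)C[C@H]2COC(=O)c2ccc(OCc3ccccc3)c(OCc3ccccc3)c2)cc(OC)c1OCc1ccccc1
F4 | step 4 | (3S,3aS,6aR)-6-[3,4-bis(benzyloxy)phenyl]-3-[4-(benzyloxy)-3,5-dimethoxyphenyl]-6-hydroxytetrahydro-1H,3H-furo[3,4-c]furan-1-one (bicyclic hemiketal, C-6 anomers) | COc1cc([C@H]2OC(=O)[C@@H]3[C@H]2COC3(O)c2ccc(OCc4ccccc4)c(OCc4ccccc4)c2)cc(OC)c1OCc1ccccc1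
F5 | step 5 | lithium (2S,3R,4S)-2-[3,4-bis(benzyloxy)phenyl]-4-{(S)-[4-(benzyloxy)-3,5-dimethoxyphenyl](hydroxy)methyl}tetrahydrofuran-3-carboxylate (lithium hydroxy carboxylate) | [Li+].COc1cc([C@@H](O)[C@@H]2CO[C@H](c3ccc(OCc4ccccc4)c(OCc4ccccc4)c3)[C@@H]2C(=O)[O-])cc(OC)c1OCc1ccccc1
F6 | step 5 | (2S,3R,4S)-2-(3,4-dihydroxyphenyl)-4-[(S)-hydroxy(4-hydroxy-3,5-dimethoxyphenyl)methyl]tetrahydrofuran-3-carboxylic acid (tetrahydroxy acid) | COc1cc([C@@H](O)[C@@H]2CO[C@H](c3ccc(O)c(O)c3)[C@@H]2C(=O)O)cc(OC)c1O
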